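**Retrosynthetic overview**
1. Target ⇒ dibenzyl ether of a 1-hydroxy-2,6-diaryl-3,7-dioxabicyclo[3.3.0]octane (1-hydroxypinoresinol skeleton). Hydrogenolysis of the C6–O7 benzylic bond turns ring B into the 4-benzyl and 3-CH2OH groups; the cis ring fusion already holds OH anti to the benzyl group and the 2-aryl group exo.
2. Bicycle ⇒ acyclic (R)-α-cinnamyloxy α'-silyloxy ketone by one Lewis-acid Prins bicyclisation: C–C bond closes ring A, then the CH2O oxygen captures the benzylic cation to close ring B.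
3. Ketone ⇒ oxidation of the alcohol from invertive benzylic opening of a Sharpless epoxide by the same cinnamyl alcohol; L-(+)-DET is the only source of chirality.
4. Both C6–C3 halves ⇒ one allylic alcohol from O-benzylvanillin (HWE, DIBAL-H).
5. Ring order: oxirane (temporary) → oxolane A and oxolane B together → ring B reopened in the last step.

Assumptions: a one-flask sequence whose intermediate is not isolated counts as one step. Lignan locants are used in the explanations: C7 = ArCH–O, C8 = carbinol carbon, C9 = CH2O on C8; C7'/C8'/C9' = benzylic carbon, ring CH and ring OCH2 of the cinnamyl half. The regiochemistry of step 7 and the stereochemical course of steps 4 and 6 are predictions from mechanism, not verified results.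

**Step 1**
Reactants: 1 4-(benzyloxy)-3-methoxybenzaldehyde; 2 triethyl phosphonoacetate
Product: 3 ethyl (2E)-3-[4-(benzyloxy)-3-methoxyphenyl]prop-2-enoate
Conditions: NaH, THF, 0 °C → rt
Reagents that add atoms: none
Why: Horner–Wadsworth–Emmons olefination of an aromatic aldehyde with a stabilised phosphonate gives the (E)-enoate almost exclusively; no stereocentre is formed.

**Step 2**
Reactants: 3 ethyl (2E)-3-[4-(benzyloxy)-3-methoxyphenyl]prop-2-enoate
Product: 4 (2E)-3-[4-(benzyloxy)-3-methoxyphenyl]prop-2-en-1-ol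
Conditions: DIBAL-H (2.5 equiv), CH2Cl2, −78 → 0 °C; Rochelle salt
Reagents that add atoms: none
Why: DIBAL-H 1,2-reduction of an enoate gives the (E)-allylic alcohol without touching the alkene or the benzyl ether; this alcohol supplies both halves of the target.

**Step 3**
Reactants: 4 (2E)-3-[4-(benzyloxy)-3-methoxyphenyl]prop-2-en-1-ol
Product: 6 tert-butyl{[(2S,3S)-3-(4-benzyloxy-3-methoxyphenyl)oxiran-2-yl]methoxy}dimethylsilane, via (2S,3S)-epoxy alcohol 5 (not isolated)
Conditions: Ti(OiPr)4 (10 mol%), L-(+)-DET (12 mol%), TBHP, 4 Å MS, CH2Cl2, −20 °C; then P(OMe)3; then Et3N, DMAP (cat.), TBSCl, −20 → 0 °C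
Reagents that add atoms: tert-butyl hydroperoxide CC(C)(C)OO; tert-butyl(chloro)dimethylsilane CC(C)(C)[Si](C)(C)Cl
Why: Sharpless asymmetric epoxidation of an (E)-allylic alcohol with L-(+)-DET sets both epoxide carbons as (2S,3S) under catalyst control, and in situ silylation (Sharpless in situ derivatisation) traps the acid-labile electron-rich epoxy alcohol without an acidic aqueous work-up.

**Step 4**
Reactants: 6 tert-butyl{[(2S,3S)-3-(4-benzyloxy-3-methoxyphenyl)oxiran-2-yl]methoxy}dimethylsilane; 4 (2E)-3-[4-(benzyloxy)-3-methoxyphenyl]prop-2-en-1-ol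
Product: 7 (2S,3R)-3-[4-(benzyloxy)-3-methoxyphenyl]-3-{[(2E)-3-[4-(benzyloxy)-3-methoxyphenyl]prop-2-en-1-yl]oxy}-1-{[tert-butyl(dimethyl)silyl]oxy}propan-2-ol
Conditions: 4 (2.5 equiv, excess recovered), BF3·OEt2 (10 mol%), CH2Cl2, −40 °C
Reagents that add atoms: none
Why: Lewis-acid-catalysed alcoholysis of a 3-aryl-2,3-epoxy silyl ether occurs at the benzylic carbon with inversion, turning the (3S)-epoxide carbon into the (R)-configured ether carbon C7; any retention diastereomer is separable because C8 is still stereogenic, which protects the ee.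

**Step 5**
Reactants: 7 (2S,3R)-3-[4-(benzyloxy)-3-methoxyphenyl]-3-{[(2E)-3-[4-(benzyloxy)-3-methoxyphenyl]prop-2-en-1-yl]oxy}-1-{[tert-butyl(dimethyl)silyl]oxy}propan-2-ol
Product: 8 (1R)-1-[4-(benzyloxy)-3-methoxyphenyl]-1-{[(2E)-3-[4-(benzyloxy)-3-methoxyphenyl]prop-2-en-1-yl]oxy}-3-{[tert-butyl(dimethyl)silyl]oxy}propan-2-one
Conditions: Dess–Martin periodinane, CH2Cl2, 0 °C → rt
Reagents that add atoms: none
Why: Dess–Martin oxidation of the secondary alcohol is non-enolising, so it removes the C8 stereocentre and leaves the benzylic α-stereocentre C7 (R) intact.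

**Step 6**
Reactants: 8 (1R)-1-[4-(benzyloxy)-3-methoxyphenyl]-1-{[(2E)-3-[4-(benzyloxy)-3-methoxyphenyl]prop-2-en-1-yl]oxy}-3-{[tert-butyl(dimethyl)silyl]oxy}propan-2-one
Product: 10 (1S,2R,5R,6S)-2,6-bis[4-(benzyloxy)-3-methoxyphenyl]-3,7-dioxabicyclo[3.3.0]octan-1-ol, via Prins benzylic cation 9 (not isolated)
Conditions: SnCl4 (1.1 equiv), CH2Cl2 (0.01 M), −78 °C; sat. aq. NaHCO3 at −78 °C
Reagents that add atoms: none
Why: Proposed new method: the SnCl4-activated ketone C8 is attacked 5-exo by the electron-rich (E)-styrene (Prins C–C closure of ring A through a chair-like transition state with the C7 aryl equatorial, so this aryl ends trans to the C8' side chain) to give p-alkoxybenzylic cation 9, which is captured at once by the CH2O–Si oxygen with loss of TBSCl (ring B); only a cis-fused bicycle can close, so C8 (OH cis to the C7 aryl, anti to C7') and C8' follow from the preset (R)-C7 centre, the wrong-face adduct reverts by retro-Prins fragmentation and the C6 aryl settles exo (its configuration is erased in step 7 anyway); the closest known reactions are Lewis-acid Prins cyclisations of keto-alkenes (the first stage of catalytic carbonyl–olefin metathesis, here interrupted by an oxygen nucleophile) and Prins/etherification cascades terminated by silyl ethers.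

**Step 7**
Reactants: 10 (1S,2R,5R,6S)-2,6-bis[4-(benzyloxy)-3-methoxyphenyl]-3,7-dioxabicyclo[3.3.0]octan-1-ol
Product: 12 (2R,3S,4S)-2-(4-hydroxy-3-methoxyphenyl)-4-[(4-hydroxy-3-methoxyphenyl)methyl]-3-(hydroxymethyl)oxolan-3-ol, via 1-hydroxypinoresinol 11 (not isolated)
Conditions: H2 (1 atm), 10% Pd/C, EtOAc–EtOH, rt, stopped after 3 equiv H2
Reagents that add atoms: none
Why: Benzylic hydrogenolysis first removes both O-benzyl groups and then cleaves the p-hydroxybenzylic C6–O7 bond, which is less hindered and less deactivated than C2–O3 (flanked by the quaternary carbinol carbon), the same reaction type as pinoresinol → lariciresinol; C7' becomes CH2 and the three remaining stereocentres are untouched.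

**Compound list**
1 | 4-(benzyloxy)-3-methoxybenzaldehyde | COc1cc(C=O)ccc1OCc1ccccc1 | starting material
2 | triethyl phosphonoacetate | CCOC(=O)CP(=O)(OCC)OCC | starting material
3 | ethyl (2E)-3-[4-(benzyloxy)-3-methoxyphenyl]prop-2-enoate | CCOC(=O)/C=C/c1ccc(OCc2ccccc2)c(OC)c1 | intermediate
4 | (2E)-3-[4-(benzyloxy)-3-methoxyphenyl]prop-2-en-1-ol | OC/C=C/c1ccc(OCc2ccccc2)c(OC)c1 | intermediate
5 | [(2S,3S)-3-(4-benzyloxy-3-methoxyphenyl)oxiran-2-yl]methanol | OC[C@@H]1O[C@H]1c1ccc(OCc2ccccc2)c(OC)c1 | intermediate (not isolated)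
6 | tert-butyl{[(2S,3S)-3-(4-benzyloxy-3-methoxyphenyl)oxiran-2-yl]methoxy}dimethylsilane | CC(C)(C)[Si](C)(C)OC[C@@H]1O[C@H]1c1ccc(OCc2ccccc2)c(OC)c1 | intermediate
7 | (2S,3R)-3-[4-(benzyloxy)-3-methoxyphenyl]-3-{[(2E)-3-[4-(benzyloxy)-3-methoxyphenyl]prop-2-en-1-yl]oxy}-1-{[tert-butyl(dimethyl)silyl]oxy}propan-2-ol | COc1cc(/C=C/CO[C@H](c2ccc(OCc3ccccc3)c(OC)c2)[C@@H](O)CO[Si](C)(C)C(C)(C)C)ccc1OCc1ccccc1 | intermediate
8 | (1R)-1-[4-(benzyloxy)-3-methoxyphenyl]-1-{[(2E)-3-[4-(benzyloxy)-3-methoxyphenyl]prop-2-en-1-yl]oxy}-3-{[tert-butyl(dimethyl)silyl]oxy}propan-2-one | COc1cc(/C=C/CO[C@H](c2ccc(OCc3ccccc3)c(OC)c2)C(=O)CO[Si](C)(C)C(C)(C)C)ccc1OCc1ccccc1 | intermediate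
9 | Prins benzylic cation: (2R,3S,4S)-oxolane with 2-aryl, 3-O–SnCl4⁻, 3-CH2OTBS and 4-(aryl-CH⁺), aryl = 4-benzyloxy-3-methoxyphenyl (SMILES drawn as the tin-free alkoxide) | COc1cc(ccc1OCc1ccccc1)[CH+][C@H]1CO[C@H](c2ccc(OCc3ccccc3)c(OC)c2)[C@@]1([O-])CO[Si](C)(C)C(C)(C)C | intermediate (not isolated)
10 | (1S,2R,5R,6S)-2,6-bis[4-(benzyloxy)-3-methoxyphenyl]-3,7-dioxabicyclo[3.3.0]octan-1-ol | COc1cc(ccc1OCc1ccccc1)[C@@H]1[C@H]2CO[C@H](c3ccc(OCc4ccccc4)c(OC)c3)[C@@]2(O)CO1 | intermediate
11 | (1S,2R,5R,6S)-2,6-bis(4-hydroxy-3-methoxyphenyl)-3,7-dioxabicyclo[3.3.0]octan-1-ol (1-hydroxypinoresinol) | COc1cc(ccc1O)[C@@H]1[C@H]2CO[C@H](c3ccc(O)c(OC)c3)[C@@]2(O)CO1 | intermediate (not isolated)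
12 | (2R,3S,4S)-2-(4-hydroxy-3-methoxyphenyl)-4-[(4-hydroxy-3-methoxyphenyl)methyl]-3-(hydroxymethyl)oxolan-3-ol (olivil) | COc1cc(C[C@H]2CO[C@H](c3ccc(O)c(OC)c3)[C@@]2(O)CO)ccc1O | target

**Step count**
Total: 7 steps. Longest linear sequence: 7 steps (1 → 3 → 4 → 6 → 7 → 8 → 10 → 12); alcohol 4 re-enters in step 4, so there is no separate branch.

**Three steps most likely to fail**

Step 4 (epoxide opening). A p-alkoxyaryl epoxide opens with some SN1 character, so retention can compete with inversion; Meinwald rearrangement and acid ionisation of the cinnamyl alcohol are further side paths. The fallback sets the C7 centre by catalyst-controlled carbene insertion instead of substitution; it sets out from 6 and comes back at 8. Bi(OTf)3-catalysed Meinwald rearrangement (1,2-hydride shift) of 6 gives the achiral benzyl ketone F1. Regitz diazo transfer (p-ABSA, DBU, MeCN) at the benzylic methylene gives the α-aryl diazo ketone F2. Enantioselective O–H insertion of the rhodium carbenoid from F2 into alcohol 4 (Rh2(TPA)4 with a chiral spiro phosphoric acid as proton shuttle) then gives 8 directly.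

Step 6 (Prins bicyclisation). The Lewis acid may ionise the 4-alkoxycinnamyl ether, or the alkoxide may close an oxetane and lead to carbonyl–olefin metathesis. Enolisation of 8 or benzylic ionisation at C2 of 10 would erode ee. The fallback replaces the cationic bicyclisation by a reductive radical monocyclisation; it sets out from 8 and comes back at 12. SmI2/HMPA/t-BuOH in THF at −78 °C (ketyl–olefin 5-exo cyclisation; chair transition state with aryl equatorial and O–Sm anti to the styrene terminus, same relative configuration) gives the silyl-protected dibenzyl olivil F3. Brief H2, Pd/C removes the benzyl ethers to give 9-O-silyl olivil F4, and TBAF in THF gives 12.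

Step 7 (regioselective hydrogenolysis). The wrong benzylic C–O bond (C2–O3) could cleave, or both could, giving the seco-lignan. The fallback fixes the regiochemistry by cation stability instead of surface hydrogenolysis; it sets out from 10 and comes back at 12. Et3SiH, BF3·OEt2 in CH2Cl2 at −78 °C ionises only C6–O7 (its cation is not β to the carbinol oxygen) and delivers hydride to give O,O'-dibenzyl olivil F5. Short transfer hydrogenolysis (Pd/C, 1,4-cyclohexadiene) then removes the two benzyl ethers to give 12.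

**Further compounds**
F1 | step 4 | 1-[4-(benzyloxy)-3-methoxyphenyl]-3-{[tert-butyl(dimethyl)silyl]oxy}propan-2-one | COc1cc(CC(=O)CO[Si](C)(C)C(C)(C)C)ccc1OCc1ccccc1
F2 | step 4 | 1-[4-(benzyloxy)-3-methoxyphenyl]-3-{[tert-butyl(dimethyl)silyl]oxy}-1-diazopropan-2-one | COc1cc(C(=[N+]=[N-])C(=O)CO[Si](C)(C)C(C)(C)C)ccc1OCc1ccccc1
F3 | step 6 | (2R,3S,4S)-2-[4-(benzyloxy)-3-methoxyphenyl]-4-{[4-(benzyloxy)-3-methoxyphenyl]methyl}-3-({[tert-butyl(dimethyl)silyl]oxy}methyl)oxolan-3-ol | COc1cc(C[C@H]2CO[C@H](c3ccc(OCc4ccccc4)c(OC)c3)[C@@]2(O)CO[Si](C)(C)C(C)(C)C)ccc1OCc1ccccc1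
F4 | step 6 | (2R,3S,4S)-3-({[tert-butyl(dimethyl)silyl]oxy}methyl)-2-(4-hydroxy-3-methoxyphenyl)-4-[(4-hydroxy-3-methoxyphenyl)methyl]oxolan-3-ol | COc1cc(C[C@H]2CO[C@H](c3ccc(O)c(OC)c3)[C@@]2(O)CO[Si](C)(C)C(C)(C)C)ccc1O
F5 | step 7 | (2R,3S,4S)-2-[4-(benzyloxy)-3-methoxyphenyl]-4-{[4-(benzyloxy)-3-methoxyphenyl]methyl}-3-(hydroxymethyl)oxolan-3-ol | COc1cc(C[C@H]2CO[C@H](c3ccc(OCc4ccccc4)c(OC)c3)[C@@]2(O)CO)ccc1OCc1ccccc1
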